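A direct plan would condense aroylacetate A1 (from a protected ring B phenol by Friedel–Crafts acetylation and Claisen homologation) with hydroquinone A2 in a melt to give flavone A3, and would end with a Lewis-acid deprotection. Its weakest steps would be the melt that closes ring C (about 240 °C with an air-sensitive hydroquinone and a benzyl ether; tar and low conversion would be likely), the acetylation and homologation of ring B (two steps that would add only a three-carbon handle), and the reduction that would make A2 just before use (a step with no gain in complexity).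

The route rests on the C2–C1' bond between ring C and ring B, made by a twofold C–H coupling of a 2-unsubstituted chromone with the benzyl ether of 2,5-dimethoxyphenol. The step exploits the 2',4',5'-oxygenation of ring B: C1' is the one CH that lies para to one oxygen and ortho to another, so the arene, unfunctionalised at carbon, should react exactly where the target needs the bond, at the electrophilic C2 of the pyranone. One operation joins the halves with no handle on either carbon. Ring C is closed earlier, under mild acid, on a catalogue acetophenone that already fixes the ring A pattern, so the melt, the ring B acylation and homologation, and the hydroquinone all disappear.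

Key step: step 5

Remark: the target is achiral, so no stereocentre has to be set; acetophenone 1 is taken as a catalogue compound.

Step 1
Reactants: 1 1-(6-hydroxy-2,3,4-trimethoxyphenyl)ethan-1-one; 2 N,N-dimethylformamide dimethyl acetal
Product: 4 5,6,7-trimethoxy-4H-chromen-4-one, via enaminone 3 (not isolated)
Conditions: Me2NCH(OMe)2 (2 equiv), toluene, 100 °C; then conc. HCl, CH2Cl2, 40 °C
Reagents that add atoms: N,N-dimethylformamide dimethyl acetal 2, COC(OC)N(C)C
Why: Enaminone route to chromones, in which the methyl ketone condenses with the formamide acetal and acid then triggers conjugate addition of the chelated 6-hydroxyl and loss of dimethylamine; only the 5,6,7-trimethoxy pattern can result because 1 has a single free hydroxyl.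

Step 2
Reactants: 4 5,6,7-trimethoxy-4H-chromen-4-one
Product: 5 5,6-dihydroxy-7-methoxy-4H-chromen-4-one
Conditions: BBr3 (2.2 equiv), CH2Cl2, −78 to 0 °C; then MeOH, H2O
Reagents that add atoms: none
Why: Lewis-acid ether cleavage directed by the C4 carbonyl, in which boron held by the carbonyl should cleave the peri 5-methoxy group first and the boron aryloxide so formed should then draw the neighbouring 6-methoxy group (the twisted, most basic middle ether) into a five-membered borate, while the in-plane 7-methoxy group, a vinylogous ester oxygen, should survive the limited reagent at or below 0 °C.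

Step 3
Reactants: 5 5,6-dihydroxy-7-methoxy-4H-chromen-4-one; 6 benzyl bromide
Product: 7 5,6-bis(benzyloxy)-7-methoxy-4H-chromen-4-one
Conditions: BnBr (3 equiv), K2CO3, DMF, 60 °C, under Ar
Reagents that add atoms: benzyl bromide 6, BrCc1ccccc1
Why: Williamson ether synthesis, in which the free 6-hydroxyl should react first and the chelated 5-hydroxyl should follow with excess bromide and mild heating, under argon because the catecholate is oxidised by air.

Step 4
Reactants: 8 2,5-dimethoxyphenol; 6 benzyl bromide
Product: 9 2-(benzyloxy)-1,4-dimethoxybenzene
Conditions: BnBr, K2CO3, acetone, reflux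
Reagents that add atoms: benzyl bromide 6, BrCc1ccccc1
Why: Williamson ether synthesis on the only hydroxyl of 8, which masks the future 4'-hydroxyl as a strong para donor for the coupling.

Step 5
Reactants: 7 5,6-bis(benzyloxy)-7-methoxy-4H-chromen-4-one; 9 2-(benzyloxy)-1,4-dimethoxybenzene
Product: 10 5,6-bis(benzyloxy)-2-[4-(benzyloxy)-2,5-dimethoxyphenyl]-7-methoxy-4H-chromen-4-one
Conditions: Pd(OAc)2 (10 mol %), AgOAc (3 equiv), CsO2CCMe3 (1 equiv), Me3CCO2H, 9 (5 equiv, excess recovered), 110 °C
Reagents that add atoms: none
Why: Divalent palladium pivalate should metalate arene 9 at C5 by a carboxylate-assisted, electrophilic C–H cleavage; the aryl–palladium species should then add across C2=C3 of chromone 7 with the aryl group going to the β-carbon C2, and the palladium enolate so formed should lose hydride from C2 (after epimerisation through its oxygen-bound form) to restore the pyranone, while AgOAc returns zerovalent palladium to the divalent state. The closest known reaction type is the palladium-catalysed cross-dehydrogenative coupling of chromones with simple arenes at C2, a relative of the Fujiwara–Moritani reaction. No ring is closed and no stereocentre is formed; the step makes only the C2–C1' bond. On the arene, C5 (para to the benzyloxy group, ortho to a methoxy group) is the most electron-rich unhindered CH, whereas C3 lies between two alkoxy groups and C6 has a single ortho donor, which is the site preference that 1,2,4-trialkoxybenzenes show towards electrophiles. On the chromone, the polarity of the enone sends the aryl group to C2 and the metal to C3. The phenyl rings of the benzyl groups are far poorer partners for the electrophilic metalation than the trialkoxyarene, which is used in excess to outrun its own oxidative dimerisation.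

Step 6
Reactants: 10 5,6-bis(benzyloxy)-2-[4-(benzyloxy)-2,5-dimethoxyphenyl]-7-methoxy-4H-chromen-4-one
Product: 11 5,6-dihydroxy-2-(4-hydroxy-2,5-dimethoxyphenyl)-7-methoxy-4H-chromen-4-one
Conditions: H2 (1 atm), Pd/C (10 wt % Pd), EtOAc/MeOH, rt; work-up without base under Ar
Reagents that add atoms: none
Why: Catalytic hydrogenolysis of the three aryl benzyl ethers, which should leave the four methyl ethers and, at 1 atm and room temperature, the conjugated C2=C3 bond of the flavone untouched.

Compound list
1 | 1-(6-hydroxy-2,3,4-trimethoxyphenyl)ethan-1-one | CC(=O)c1c(O)cc(OC)c(OC)c1OC | starting material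
2 | N,N-dimethylformamide dimethyl acetal | COC(OC)N(C)C | starting material
3 | (2E)-3-(dimethylamino)-1-(6-hydroxy-2,3,4-trimethoxyphenyl)prop-2-en-1-one (enaminone) | CN(C)/C=C/C(=O)c1c(O)cc(OC)c(OC)c1OC | intermediate (not isolated)
4 | 5,6,7-trimethoxy-4H-chromen-4-one | COc1cc2occc(=O)c2c(OC)c1OC | intermediate
5 | 5,6-dihydroxy-7-methoxy-4H-chromen-4-one | COc1cc2occc(=O)c2c(O)c1O | intermediate
6 | benzyl bromide | BrCc1ccccc1 | starting material
7 | 5,6-bis(benzyloxy)-7-methoxy-4H-chromen-4-one | COc1cc2occc(=O)c2c(OCc2ccccc2)c1OCc1ccccc1 | intermediate
8 | 2,5-dimethoxyphenol | COc1ccc(OC)c(O)c1 | starting material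
9 | 2-(benzyloxy)-1,4-dimethoxybenzene | COc1ccc(OC)c(OCc2ccccc2)c1 | intermediate
10 | 5,6-bis(benzyloxy)-2-[4-(benzyloxy)-2,5-dimethoxyphenyl]-7-methoxy-4H-chromen-4-one | COc1cc(-c2cc(=O)c3c(OCc4ccccc4)c(OCc4ccccc4)c(OC)cc3o2)c(OC)cc1OCc1ccccc1 | intermediate
11 | 5,6-dihydroxy-2-(4-hydroxy-2,5-dimethoxyphenyl)-7-methoxy-4H-chromen-4-one | COc1cc(-c2cc(=O)c3c(O)c(O)c(OC)cc3o2)c(OC)cc1O | target

Total step count: 6. Longest linear sequence: 5 steps (steps 1, 2, 3, 5, 6).

Steps most likely to fail

Step 5. The electron-rich arene could dimerise oxidatively faster than it adds to the chromone, or the metalation could spread over more than one site, so that conversion of 7 stalls. The fallback would set out from 9 and 7 and come back at 10, and would fix the site on ring B by halogenation. Bromination of 9 (NBS, MeCN, 0 °C) should give 1-(benzyloxy)-4-bromo-2,5-dimethoxybenzene F1 at the same para position. Lithium–bromine exchange and borylation (n-BuLi, B(OiPr)3, THF, −78 °C; aq. HCl) should give [4-(benzyloxy)-2,5-dimethoxyphenyl]boronic acid F2. Conjugate addition of F2 to chromone 7 under divalent palladium catalysis (Pd(O2CCF3)2, 2,2'-bipyridine, aqueous THF/AcOH, 60 °C) should give the racemic flavanone (2RS)-5,6-bis(benzyloxy)-2-[4-(benzyloxy)-2,5-dimethoxyphenyl]-7-methoxy-2,3-dihydro-4H-chromen-4-one F3. Dehydrogenation (DDQ, dioxane, 100 °C) should then give 10.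

Step 2. The cleavage could run on to the 7-methoxy group or stop after the 5-position, giving mixtures of partly demethylated chromones. The fallback would set out from 4 and come back at 5, and would give up differentiation by cleavage. Exhaustive demethylation (48% HBr, AcOH, reflux) should give 5,6,7-trihydroxy-4H-chromen-4-one F4. One equivalent of MeI with K2CO3 in DMF at room temperature under argon should then methylate only the 7-hydroxyl, because it is the most acidic of the three (para to the ring carbonyl, whereas the 5-hydroxyl is chelated and the 6-hydroxyl lacks this conjugation).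

Step 3. The carbonate could open the 2-unsubstituted pyranone, or the chelated 5-hydroxyl could resist alkylation while the catecholate is oxidised. The fallback would set out from 5 and come back at 11, and would bridge the catechol without base. Heating 5 with Ph2CCl2 (diphenyl ether, 170 °C) should give the ketal 7-methoxy-5,6-[(diphenylmethylene)bis(oxy)]-4H-chromen-4-one F5. F5 would take the place of 7 under the conditions of step 5 to give 2-[4-(benzyloxy)-2,5-dimethoxyphenyl]-7-methoxy-5,6-[(diphenylmethylene)bis(oxy)]-4H-chromen-4-one F6. Hydrogenolysis under the conditions of step 6 should cleave the ketal and the benzyl ether together to give 11.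

Further compounds
F1 | step 5 | 1-(benzyloxy)-4-bromo-2,5-dimethoxybenzene | COc1cc(Br)c(OC)cc1OCc1ccccc1
F2 | step 5 | [4-(benzyloxy)-2,5-dimethoxyphenyl]boronic acid | COc1cc(B(O)O)c(OC)cc1OCc1ccccc1
F3 | step 5 | (2RS)-5,6-bis(benzyloxy)-2-[4-(benzyloxy)-2,5-dimethoxyphenyl]-7-methoxy-2,3-dihydro-4H-chromen-4-one (racemic) | COc1cc(C2CC(=O)c3c(OCc4ccccc4)c(OCc4ccccc4)c(OC)cc3O2)c(OC)cc1OCc1ccccc1
F4 | step 2 | 5,6,7-trihydroxy-4H-chromen-4-one | Oc1cc2occc(=O)c2c(O)c1O
F5 | step 3 | 7-methoxy-5,6-[(diphenylmethylene)bis(oxy)]-4H-chromen-4-one | COc1cc2occc(=O)c2c2c1OC(c1ccccc1)(c1ccccc1)O2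
F6 | step 3 | 2-[4-(benzyloxy)-2,5-dimethoxyphenyl]-7-methoxy-5,6-[(diphenylmethylene)bis(oxy)]-4H-chromen-4-one | COc1cc2oc(-c3cc(OC)c(OCc4ccccc4)cc3OC)cc(=O)c2c2c1OC(c1ccccc1)(c1ccccc1)O2
A1 | direct plan | ethyl 3-[4-(benzyloxy)-2,5-dimethoxyphenyl]-3-oxopropanoate | CCOC(=O)CC(=O)c1cc(OC)c(OCc2ccccc2)cc1OC
A2 | direct plan | 2,6-dimethoxybenzene-1,4-diol | COc1cc(O)cc(OC)c1O
A3 | direct plan | 2-[4-(benzyloxy)-2,5-dimethoxyphenyl]-6-hydroxy-5,7-dimethoxy-4H-chromen-4-one | COc1cc2oc(-c3cc(OC)c(OCc4ccccc4)cc3OC)cc(=O)c2c(OC)c1O
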